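**Retrosynthetic overview** (target numbering: C1 = quaternary C(OH)(C7H2OBz), C2 = CH–OBz next to it, C3=C4, C5 = CH–OBz, C6 = CH–OAc)
1. The ester pattern is taken back (acetylation, acetonide hydrolysis, tribenzoylation, LiAlH4) to acid 13, in which O-1/O-6 are tied as a dioxolane and C7 is a carboxyl group.
2. Key disconnection C1–C2: 13 is the Ireland–Claisen ring-contraction product of δ-lactone 10. The enabling feature is that C7(=O)–C1–C2–C3=C4 is a γ,δ-unsaturated acid and C4 is joined back to C1 through C5–C6. Tying the C7 carboxyl to C4 through oxygen therefore gives a six-membered lactone ring (O–C7–C1–C6–C5–C4) that carries the C3=C2 vinyl group on C4; its ketene acetal C7=C1 and that vinyl group form the 1,5-diene.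
3. Lactone 10 is a D-mannose derivative: mannose C-1 to C-6 become target C7, C1, C6, C5, C4, C3. C2 is one added carbon, brought in as an (E)-alkenylboronate and converted into the (E)-enol benzoate.
4. C5 and C6 are bought (mannose C-4, C-3). C1 and C2 are created together in the key step, relayed from mannose C-5 (which is spent) and from the (E)-olefin geometry.
5. Ring order: pyranose (bought) → δ-lactone (temporary) → cyclohexene, the only ring made, in step 9; the dioxolane is a temporary ring removed in step 12.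

Key step: step 9

Assumption: phenyl 1-thio-α-D-mannopyranoside (1) is taken as a catalogue carbohydrate building block; its anomeric configuration is irrelevant because C-1 becomes the lactone carbonyl.

**Step 1**
Reactants: 1 phenyl 1-thio-α-D-mannopyranoside
Product: 3 phenyl 2,3-O-isopropylidene-1-thio-α-D-mannopyranoside, via diacetonide 2 (not isolated)
Conditions: 2,2-dimethoxypropane, TsOH·H2O (cat.), acetone, 25 °C; then H2O, 25 °C; Et3N
Reagents that add atoms: 2,2-dimethoxypropane COC(C)(C)OC
Why: Acid-catalysed transacetalisation should take the cis-2,3-diol as a dioxolane and the 4,6-diol as a more labile dioxane, and mild aqueous acid should then remove only the dioxane; no stereocentre is touched.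

**Step 2**
Reactants: 3 phenyl 2,3-O-isopropylidene-1-thio-α-D-mannopyranoside
Product: 4 phenyl 2,3-O-isopropylidene-1-thio-α-D-manno-hexodialdo-1,5-pyranoside (6-aldehyde, 4-OH free)
Conditions: TEMPO (10 mol %), PhI(OAc)2, CH2Cl2, 25 °C
Reagents that add atoms: none
Why: Oxoammonium (TEMPO) oxidation is selective for the primary alcohol over the secondary 4-OH and is known to spare thioglycoside sulfur; the non-basic medium should keep C-5 intact.

**Step 3**
Reactants: 4 phenyl 2,3-O-isopropylidene-1-thio-α-D-manno-hexodialdo-1,5-pyranoside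
Product: 5 phenyl (6E)-6,7-dideoxy-2,3-O-isopropylidene-7-(4,4,5,5-tetramethyl-1,3,2-dioxaborolan-2-yl)-1-thio-α-D-manno-hept-6-enopyranoside
Conditions: Cl2CHB(pin), CrCl2, LiI, THF, 25 °C
Reagents that add atoms: 2-(dichloromethyl)-4,4,5,5-tetramethyl-1,3,2-dioxaborolane ClC(Cl)B1OC(C)(C)C(C)(C)O1
Why: Takai–Utimoto olefination with the geminal dichromium reagent should give the (E)-alkenylboronate by anti elimination from the β-oxido adduct, under non-basic conditions that spare the α-alkoxy aldehyde centre.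

**Step 4**
Reactants: 5 the (E)-alkenylboronate with free 4-OH
Product: 6 phenyl (6E)-4-O-benzoyl-6,7-dideoxy-2,3-O-isopropylidene-7-(4,4,5,5-tetramethyl-1,3,2-dioxaborolan-2-yl)-1-thio-α-D-manno-hept-6-enopyranoside
Conditions: BzCl, pyridine, DMAP (cat.), CH2Cl2, 0 → 25 °C
Reagents that add atoms: benzoyl chloride O=C(Cl)c1ccccc1
Why: DMAP-catalysed acylation of the only free hydroxyl; blocking O-4 guarantees that only the 1,5-lactone can form later.

**Step 5**
Reactants: 6 the 4-O-benzoyl alkenylboronate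
Product: 7 potassium (E)-alkenyltrifluoroborate of 6 (BF3K in place of B(pin))
Conditions: KHF2, MeOH/H2O, 25 °C
Reagents that add atoms: potassium hydrogen difluoride F.[F-].[K+]
Why: Fluoride exchange at boron converts the pinacol ester into the trifluoroborate with retention of the (E)-alkene; benzoate, acetonide and thioglycoside should tolerate the brief mildly acidic medium.

**Step 6**
Reactants: 7 the potassium (E)-alkenyltrifluoroborate
Product: 8 phenyl (6E)-4,7-di-O-benzoyl-6-deoxy-2,3-O-isopropylidene-1-thio-α-D-manno-hept-6-enopyranoside ((E)-enol benzoate)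
Conditions: PhCO2H, CuBr (10 mol %), DMAP (20 mol %), 4 Å MS, O2 (1 atm), MeCN, 60 °C
Reagents that add atoms: benzoic acid O=C(O)c1ccccc1
Why: Chan–Lam-type oxidative copper-catalysed C–O coupling of alkenyltrifluoroborates with carboxylic acids is stereoretentive, so the (E)-borate should give the (E)-enol benzoate that the key step needs.

**Step 7**
Reactants: 8 the (E)-enol benzoate thioglycoside
Product: 9 (6E)-4,7-di-O-benzoyl-6-deoxy-2,3-O-isopropylidene-D-manno-hept-6-enopyranose (lactol, both anomers)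
Conditions: NBS, acetone/H2O (9:1), −15 °C
Reagents that add atoms: water O
Why: Thioglycoside hydrolysis by bromonium activation of sulfur and capture of the oxocarbenium ion by water; the electron-poor enol ester alkene should react far more slowly than sulfur at this temperature.

**Step 8**
Reactants: 9 the lactol
Product: 10 (6E)-4,7-di-O-benzoyl-6-deoxy-2,3-O-isopropylidene-D-manno-hept-6-enono-1,5-lactone
Conditions: (nPr4N)RuO4 (5 mol %), NMO, 4 Å MS, CH2Cl2, 25 °C
Reagents that add atoms: none
Why: Ley–Griffith oxidation of a lactol to the lactone under neutral conditions; with O-4 benzoylated the δ-lactone cannot slip to the γ-lactone.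

**Step 9**
Reactants: 10 (6E)-4,7-di-O-benzoyl-6-deoxy-2,3-O-isopropylidene-D-manno-hept-6-enono-1,5-lactone
Product: 13 (3aR,4S,7R,7aS)-4,7-bis(benzoyloxy)-2,2-dimethyl-3a,4,7,7a-tetrahydro-1,3-benzodioxole-3a-carboxylic acid, via silyl ketene acetal 11 (not isolated), via trimethylsilyl ester 12 (not isolated)
Conditions: Me3SiCl/Et3N, LiN(SiMe3)2, THF, −78 °C; → 25 °C; toluene, 110 °C; then aq. citric acid
Reagents that add atoms: none
Why: LiN(SiMe3)2 removes H-2 of the lactone in the presence of Me3SiCl so that the enolate is O-silylated at once to the cyclic ketene acetal 11, whose C1=C2–O5–C5–C6=C7 array (lactone numbering) is a 1,5-diene that undergoes a [3,3]-sigmatropic Ireland–Claisen shift on heating, breaking O5–C5 and forming C2–C7; the closest known reaction type is the Ireland–Claisen ring contraction of 6-alkenyl δ-lactones to cyclohexenecarboxylic acids (and of 6-alkenyl-1,4-dioxan-2-ones to dihydropyrans). The cyclohexene is closed in a suprafacial pericyclic mode through the only geometry a six-membered lactone allows, a boat (bicyclo[2.2.2]octane-like) array in which the C-5 vinyl group reaches across the ring to C-2. The quaternary centre (target C1) is controlled by the mannose C-5 stereocentre: the new bond forms on the lactone face that carries the vinyl group, which is cis to O-3 and trans to O-4, so the carboxyl carbon ends trans to both dioxolane oxygens and cis to the 4-benzoate. The CH–OBz centre (target C2) is controlled by the (E)-geometry of the enol benzoate, which in the boat places the benzoyloxy group on the side of the carboxyl carbon and trans to the C1 oxygen. The step needs O-silylation to outrun β-elimination of O-3 and benzoyl transfer to C-2, which the internal Me3SiCl quench at −78 °C and the dioxolane (holding the C3–O bond near the enolate plane) should secure, and it needs a single olefin geometry, which the stereoretentive coupling of step 6 supplies. In one operation the chirality of C-5 is traded for two new stereocentres, the ring alkene and a free carboxyl handle.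

**Step 10**
Reactants: 13 the rearranged acid
Product: 14 (3aR,4S,7R,7aS)-3a-(hydroxymethyl)-2,2-dimethyl-3a,4,7,7a-tetrahydro-1,3-benzodioxole-4,7-diol
Conditions: LiAlH4, THF, 0 → 65 °C; then H2O, aq. NaOH
Reagents that add atoms: none
Why: Hydride reduction takes the hindered α-alkoxy acid to the primary alcohol and cleaves both benzoates (which have served as protecting groups through the rearrangement) in the same operation; the isolated ring alkene and the acetonide are inert and no stereocentre is touched.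

**Step 11**
Reactants: 14 the triol acetonide
Product: 15 [(3aR,4S,7R,7aS)-4,7-bis(benzoyloxy)-2,2-dimethyl-3a,4,7,7a-tetrahydro-1,3-benzodioxol-3a-yl]methyl benzoate
Conditions: BzCl, pyridine, DMAP (cat.), CH2Cl2, 0 → 25 °C
Reagents that add atoms: benzoyl chloride O=C(Cl)c1ccccc1
Why: Exhaustive DMAP-catalysed acylation installs the three benzoates of the target at once, while the dioxolane keeps O-1 and O-6 apart from them.

**Step 12**
Reactants: 15 the tribenzoate acetonide
Product: 16 [(1S,2S,5R,6S)-2,5-bis(benzoyloxy)-1,6-dihydroxycyclohex-3-en-1-yl]methyl benzoate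
Conditions: CF3CO2H/H2O (9:1), CH2Cl2, 0 °C
Reagents that add atoms: none
Why: Acid-catalysed acetal hydrolysis frees the cis tertiary/secondary diol; under acid, benzoyl migration is slow and the allylic esters should survive the short cold exposure.

**Step 13**
Reactants: 16 the diol
Product: 17 [(1R,2S,5R,6S)-6-acetoxy-2,5-bis(benzoyloxy)-1-hydroxycyclohex-3-en-1-yl]methyl benzoate (target)
Conditions: Ac2O, pyridine, DMAP (cat.), CH2Cl2, 0 °C
Reagents that add atoms: acetic anhydride CC(=O)OC(C)=O
Why: Acylation discriminates the secondary C6 hydroxyl from the tertiary C1 hydroxyl, which should stay free under these mild conditions.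

**Compound list**
1 | phenyl 1-thio-α-D-mannopyranoside | OC[C@H]1O[C@H](Sc2ccccc2)[C@@H](O)[C@@H](O)[C@@H]1O | starting material
2 | phenyl 2,3:4,6-di-O-isopropylidene-1-thio-α-D-mannopyranoside | CC1(C)OC[C@H]2O[C@H](Sc3ccccc3)[C@H]3OC(C)(C)O[C@H]3[C@@H]2O1 | intermediate
3 | phenyl 2,3-O-isopropylidene-1-thio-α-D-mannopyranoside | OC[C@H]1O[C@H](Sc2ccccc2)[C@H]2OC(C)(C)O[C@H]2[C@@H]1O | intermediate
4 | phenyl 2,3-O-isopropylidene-1-thio-α-D-manno-hexodialdo-1,5-pyranoside | O=C[C@H]1O[C@H](Sc2ccccc2)[C@H]2OC(C)(C)O[C@H]2[C@@H]1O | intermediate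
5 | phenyl (6E)-6,7-dideoxy-2,3-O-isopropylidene-7-(4,4,5,5-tetramethyl-1,3,2-dioxaborolan-2-yl)-1-thio-α-D-manno-hept-6-enopyranoside | CC1(C)OB(/C=C/[C@H]2O[C@H](Sc3ccccc3)[C@H]3OC(C)(C)O[C@H]3[C@@H]2O)OC1(C)C | intermediate
6 | 4-O-benzoate of 5 | CC1(C)OB(/C=C/[C@H]2O[C@H](Sc3ccccc3)[C@H]3OC(C)(C)O[C@H]3[C@@H]2OC(=O)c2ccccc2)OC1(C)C | intermediate
7 | potassium (E)-alkenyltrifluoroborate corresponding to 6 | [K+].F[B-](F)(F)/C=C/[C@H]1O[C@H](Sc2ccccc2)[C@H]2OC(C)(C)O[C@H]2[C@@H]1OC(=O)c1ccccc1 | intermediate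
8 | phenyl (6E)-4,7-di-O-benzoyl-6-deoxy-2,3-O-isopropylidene-1-thio-α-D-manno-hept-6-enopyranoside | O=C(O/C=C/[C@H]1O[C@H](Sc2ccccc2)[C@H]2OC(C)(C)O[C@H]2[C@@H]1OC(=O)c1ccccc1)c1ccccc1 | intermediate
9 | (6E)-4,7-di-O-benzoyl-6-deoxy-2,3-O-isopropylidene-D-manno-hept-6-enopyranose (anomers) | O=C(O/C=C/[C@H]1OC(O)[C@H]2OC(C)(C)O[C@H]2[C@@H]1OC(=O)c1ccccc1)c1ccccc1 | intermediate
10 | (6E)-4,7-di-O-benzoyl-6-deoxy-2,3-O-isopropylidene-D-manno-hept-6-enono-1,5-lactone | O=C(O/C=C/[C@H]1OC(=O)[C@H]2OC(C)(C)O[C@H]2[C@@H]1OC(=O)c1ccccc1)c1ccccc1 | intermediate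
11 | trimethylsilyl ketene acetal of 10 (C-1 bears OSiMe3, C-1=C-2) | O=C(O/C=C/[C@H]1OC(O[Si](C)(C)C)=C2OC(C)(C)O[C@H]2[C@@H]1OC(=O)c1ccccc1)c1ccccc1 | intermediate
12 | trimethylsilyl ester of 13 | CC1(C)O[C@H]2[C@H](OC(=O)c3ccccc3)C=C[C@H](OC(=O)c3ccccc3)[C@]2(O1)C(=O)O[Si](C)(C)C | intermediate
13 | (3aR,4S,7R,7aS)-4,7-bis(benzoyloxy)-2,2-dimethyl-3a,4,7,7a-tetrahydro-1,3-benzodioxole-3a-carboxylic acid | CC1(C)O[C@H]2[C@H](OC(=O)c3ccccc3)C=C[C@H](OC(=O)c3ccccc3)[C@]2(O1)C(=O)O | intermediate
14 | (3aR,4S,7R,7aS)-3a-(hydroxymethyl)-2,2-dimethyl-3a,4,7,7a-tetrahydro-1,3-benzodioxole-4,7-diol | CC1(C)O[C@H]2[C@H](O)C=C[C@H](O)[C@]2(O1)CO | intermediate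
15 | [(3aR,4S,7R,7aS)-4,7-bis(benzoyloxy)-2,2-dimethyl-3a,4,7,7a-tetrahydro-1,3-benzodioxol-3a-yl]methyl benzoate | CC1(C)O[C@H]2[C@H](OC(=O)c3ccccc3)C=C[C@H](OC(=O)c3ccccc3)[C@]2(O1)COC(=O)c1ccccc1 | intermediate
16 | [(1S,2S,5R,6S)-2,5-bis(benzoyloxy)-1,6-dihydroxycyclohex-3-en-1-yl]methyl benzoate | O[C@H]1[C@H](OC(=O)c2ccccc2)C=C[C@H](OC(=O)c2ccccc2)[C@]1(O)COC(=O)c1ccccc1 | intermediate
17 | [(1R,2S,5R,6S)-6-acetoxy-2,5-bis(benzoyloxy)-1-hydroxycyclohex-3-en-1-yl]methyl benzoate | CC(=O)O[C@H]1[C@H](OC(=O)c2ccccc2)C=C[C@H](OC(=O)c2ccccc2)[C@]1(O)COC(=O)c1ccccc1 | target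

**Step count and risks**
Total step count: 13. Longest linear sequence: 13 steps (from 1).

Steps most likely to fail:

Step 9. The lactone enolate may be lost before silylation by β-elimination of O-3 or by benzoyl transfer to C-2, or the amide base may attack the vinyl ester. The fallback sets out from 5, returns at 14, and runs the ring contraction on a substrate without any ester, making the C2–O bond afterwards from a C–B bond. The 4-OH of 5 is silylated (tBuMe2SiOTf, 2,6-lutidine) to the silyl ether F1. NBS in aqueous acetone should free the lactol F2, and (nPr4N)RuO4/NMO should give the borylated lactone F3. LiN(SiMe3)2/Me3SiCl should give the silyl ketene acetal F4, which on heating should rearrange through the same boat to the trimethylsilyl ester F5 and, after work-up, the allylboronate acid F6, with boron in the place of the benzoyloxy group. NaBO3·4H2O should oxidise the C–B bond with retention to the hydroxy acid F7, LiAlH4 should give the silyl-protected triol F8, and Bu4NF should remove the silyl ether to give 14.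

Step 6. The thioether may bind copper or be oxidised under Cu/O2, so that the oxidative coupling stalls and the borate is lost by protodeboronation. The fallback sets out from 6, returns at 10, and moves the C–O coupling behind the removal of sulfur. NBS in aqueous acetone should convert 6 into the lactol F9, (nPr4N)RuO4/NMO should give the boryl lactone F10, KHF2 the lactone trifluoroborate F11, and the CuBr/DMAP/O2 coupling with benzoic acid on this sulfur-free substrate should give 10.

Step 3. Chromium alkoxide formation at the free 4-OH may slow the olefination, so that the aldehyde is reduced or epimerised at C-5 instead, or the olefin geometry is not controlled. The fallback sets out from 4, returns at 6, and fixes the (E)-geometry by syn-hydroboration of an alkyne. Ohira–Bestmann homologation (dimethyl (1-diazo-2-oxopropyl)phosphonate, K2CO3, MeOH) should give the terminal alkyne F12, benzoylation (BzCl, pyridine) the alkynyl benzoate F13, and Cp2Zr(H)Cl-catalysed hydroboration with pinacolborane should give 6.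

**Further compounds**
F1 | step 9 | 4-O-(tert-butyldimethylsilyl) ether of 5 | CC1(C)OB(/C=C/[C@H]2O[C@H](Sc3ccccc3)[C@H]3OC(C)(C)O[C@H]3[C@@H]2O[Si](C)(C)C(C)(C)C)OC1(C)C
F2 | step 9 | lactol from F1 (anomers) | CC1(C)OB(/C=C/[C@H]2OC(O)[C@H]3OC(C)(C)O[C@H]3[C@@H]2O[Si](C)(C)C(C)(C)C)OC1(C)C
F3 | step 9 | (6E)-4-O-(tert-butyldimethylsilyl)-6,7-dideoxy-2,3-O-isopropylidene-7-(pinacolatoboryl)-D-manno-hept-6-enono-1,5-lactone | CC1(C)OB(/C=C/[C@H]2OC(=O)[C@H]3OC(C)(C)O[C@H]3[C@@H]2O[Si](C)(C)C(C)(C)C)OC1(C)C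
F4 | step 9 | trimethylsilyl ketene acetal of F3 | CC1(C)OB(/C=C/[C@H]2OC(O[Si](C)(C)C)=C3OC(C)(C)O[C@H]3[C@@H]2O[Si](C)(C)C(C)(C)C)OC1(C)C
F5 | step 9 | trimethylsilyl ester of F6 | CC1(C)O[C@H]2[C@H](O[Si](C)(C)C(C)(C)C)C=C[C@H](B3OC(C)(C)C(C)(C)O3)[C@]2(O1)C(=O)O[Si](C)(C)C
F6 | step 9 | 7-(tert-butyldimethylsilyloxy)-2,2-dimethyl-4-(pinacolatoboryl)-3a,4,7,7a-tetrahydro-1,3-benzodioxole-3a-carboxylic acid (configuration as in 13) | CC1(C)O[C@H]2[C@H](O[Si](C)(C)C(C)(C)C)C=C[C@H](B3OC(C)(C)C(C)(C)O3)[C@]2(O1)C(=O)O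
F7 | step 9 | 7-(tert-butyldimethylsilyloxy)-4-hydroxy-2,2-dimethyl-3a,4,7,7a-tetrahydro-1,3-benzodioxole-3a-carboxylic acid | CC1(C)O[C@H]2[C@H](O[Si](C)(C)C(C)(C)C)C=C[C@H](O)[C@]2(O1)C(=O)O
F8 | step 9 | 7-O-(tert-butyldimethylsilyl) ether of 14 | CC1(C)O[C@H]2[C@H](O[Si](C)(C)C(C)(C)C)C=C[C@H](O)[C@]2(O1)CO
F9 | step 6 | (6E)-4-O-benzoyl-6,7-dideoxy-2,3-O-isopropylidene-7-(pinacolatoboryl)-D-manno-hept-6-enopyranose (anomers) | CC1(C)OB(/C=C/[C@H]2OC(O)[C@H]3OC(C)(C)O[C@H]3[C@@H]2OC(=O)c2ccccc2)OC1(C)C
F10 | step 6 | (6E)-4-O-benzoyl-6,7-dideoxy-2,3-O-isopropylidene-7-(pinacolatoboryl)-D-manno-hept-6-enono-1,5-lactone | CC1(C)OB(/C=C/[C@H]2OC(=O)[C@H]3OC(C)(C)O[C@H]3[C@@H]2OC(=O)c2ccccc2)OC1(C)C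
F11 | step 6 | potassium (E)-alkenyltrifluoroborate corresponding to F10 | [K+].F[B-](F)(F)/C=C/[C@H]1OC(=O)[C@H]2OC(C)(C)O[C@H]2[C@@H]1OC(=O)c1ccccc1
F12 | step 3 | phenyl 6,7-dideoxy-2,3-O-isopropylidene-1-thio-α-D-manno-hept-6-ynopyranoside | C#C[C@H]1O[C@H](Sc2ccccc2)[C@H]2OC(C)(C)O[C@H]2[C@@H]1O
F13 | step 3 | 4-O-benzoate of F12 | C#C[C@H]1O[C@H](Sc2ccccc2)[C@H]2OC(C)(C)O[C@H]2[C@@H]1OC(=O)c1ccccc1
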